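The data stem from a simulated flask for an exercise; the scatter is artificial.

In a one-step world J + G gives D one for one, so cD cannot pass the smaller charge, that of the limiting reagent, and equal equivalents of G and J are the zero of my scale. I therefore fold charges and time into one number, the share s: cD at a given time over the charge of the limiting reagent.

| flask | J | G | Q | remark | time |
|---|---|---|---|---|---|
| grey | 0.78 M | 0.18 equiv | 0.18 mol% | run made earlier |  |
| blue | 0.78 M | 0.76 equiv | 0.18 mol% | run made earlier |  |
| ochre | 0.78 M | 2.8 equiv | 0.18 mol% | run made earlier |  |
| south | 0.78 M | 0.200 equiv | 0.18 mol% |  | 2.0 h |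
| north-west | 0.78 M | 0.400 equiv | 0.18 mol% |  | 2.0 h |
| west | 0.78 M | 0.800 equiv | 0.18 mol% |  | 2.0 h |
| east | 0.78 M | 1.50 equiv | 0.18 mol% |  | 2.0 h |
| south-west | 0.78 M | 3.00 equiv | 0.18 mol% |  | 2.0 h |

- grey (time / min: D / %): 8.00: 8.2; 20.0: 7.9; 40.0: 3.9; 60.0: 1.8
- blue (time / min: D / %): 8.00: 31.7; 20.0: 24.9; 40.0: 16.4; 60.0: 8.5
- ochre (time / min: D / %): 5.00: 57.4; 12.0: 46.2; 25.0: 29.1; 60.0: 13.5

(readings scatter by 1 percentage point)

- "hardly changes" means that all values lie within two and a half points (for a concentration: within two and a half percent of the largest)

- [D] at the end for south, north-west, west, east, south-west, in this order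
- how the row runs (hardly changes / rises all the way / falls, then rises / falls all the way / rises, then falls)

The readings of grey, blue and ochre fall instead of holding, so these flasks have more in them than one step, but s can still be tested. At 40.0 min grey has s = 21.7% and blue 21.6%, though their charges of G differ by a factor of 4.22. At 60.0 min grey has 10.0%, blue 11.2% and ochre, where J is limiting, 13.5%; these are scattered readings, and I carry one number for the three, with ochre higher than blue.

To reach 2.0 h I take ochre's last fall, 0.0219 /min, and run it on from 60.0 min. That gives 3.62%, my estimate of the share s at the asked time. As read, ochre's fall has slowed from 0.0356 /min to this rate, being slower now than before, so I expect s to come out above 3.62% rather than below it. Multiplying by the limiting charge gives 0.00564 M for south and 0.0282 M for east and south-west alike, so my row rises up to the symmetric point and then stays level.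

The forecast differs from this, with 0.0033 M, 0.0065 M, 0.013 M, 0.019 M and 0.021 M, and its words are “It rises all the way, flattening at the end”.

The flasks give 0.0103 M, 0.0208 M, 0.0426 M, 0.0521 M and 0.0503 M: rises, then falls, turning at 1.2 equiv.

    J + G ⇌ D (K = 4.90 /M, k = 38.0 /M/h)
    J + G ⇌ X (K = 80.0 /M, k = 15.0 /M/h)
    D + Q ⇌ X + Q, rate k3*[Q]*[D] forward; the back reaction follows from the equilibrium constant (k = 38.0 /M/h)
    Q + D → L (k = 3.20 /M/h)

At the end s comes out at 6.60% for south, 6.83% for west and 6.45% for south-west, close together, with south at about twice my 3.62%. This goes with south-west, where D stands at 6.45% after 2.00 h and still at 5.72% after 20.0 h. Carried to north-west, 3.62% gives 0.0113 M, and that flask holds 0.0208 M.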